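**Plan**

1. Target: (2S)-5-hydroxy-7-methoxy-2-(4-methoxyphenyl)-8-prenylchroman-4-one (flavanone numbering O1, C2, C3, C4, C4a, C5–C8, C8a; ring A is the benzo ring, ring C the pyranone ring, ring B the 4-methoxyphenyl group).
2. Cuts, in retrosynthetic order: the tert-butyl ether on O5 (a helper); then C3–C4 and O1–C8a of ring C in one operation; then, on ring A, the C5–O bond and the C8–prenyl bond, back to 2,6-difluoro-4-methoxybenzonitrile.
3. Enabling feature: C4 is an aryl carbonyl carbon whose ring A neighbour C4a lies between two oxygen-bearing carbons (C5 and C8a), and O1 stands 1,3 to C4 across C2–C3. Ring A with C4 can therefore act as a 1,3-bis-electrophile (nitrile carbon plus ortho C–F) and O1–C2–C3 as a 1,3-dianion.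
4. Forward order: rings A and B are bought; the prenyl group goes onto the symmetric difluoronitrile and then shields its neighbouring fluorine, so that tert-butoxide takes the other one (the later O5); ring C is closed last by a [3+3] annulation with a β-oxido alkyllithium.
5. Stereochemistry: C2 is set by catalyst-controlled transfer hydrogenation of a chloroketone and carried through. C4 is kept at the ketimine level (helper oxidation level) during the basic phase, so that no aldolate or enolate can scramble C2, and is hydrolysed at the end of the key step.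

Key step: step 4

Remark: 2,6-difluoro-4-methoxybenzonitrile and 2-chloro-1-(4-methoxyphenyl)ethanone are taken as commercially available.

**Step 1**
Reactants: 1 2,6-difluoro-4-methoxybenzonitrile
Product: 4 2,6-difluoro-4-methoxy-3-(3-methylbut-2-en-1-yl)benzonitrile, via aryllithium 2 (not isolated), via arylcopper 3 (not isolated)
Conditions: lithium 2,2,6,6-tetramethylpiperidide (LiTMP, 1.05 equiv), THF, −78 °C; CuBr·SMe2 (1.0 equiv), −78 °C; prenyl bromide, −78 to 0 °C
Reagents that add atoms: prenyl bromide (1-bromo-3-methylbut-2-ene), CC(C)=CCBr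
Why: Directed ortho-metalation followed by copper-mediated allylic substitution: the two ring C–H bonds of 1 are equivalent by symmetry and each lies between F and OMe, so LiTMP should remove that proton without a choice of site, and arylcopper 3 should couple with prenyl bromide at its unsubstituted carbon (SN2 mode), while the low temperature keeps 2 from losing LiF or adding to a nitrile.

**Step 2**
Reactants: 4 2,6-difluoro-4-methoxy-3-(3-methylbut-2-en-1-yl)benzonitrile
Product: 5 6-tert-butoxy-2-fluoro-4-methoxy-3-(3-methylbut-2-en-1-yl)benzonitrile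
Conditions: KOt-Bu (1.05 equiv), THF, −20 to 0 °C
Reagents that add atoms: potassium tert-butoxide, CC(C)(C)[O-].[K+]
Why: Nucleophilic aromatic substitution (SNAr) activated by the ortho nitrile: attack at either fluorine-bearing carbon puts the charge on the same three ring carbons, so the choice should be steric, and the bulky tert-butoxide should take the fluorine that has H and not the prenyl CH2 as its neighbour, after which the more electron-rich ring resists a second substitution.

**Step 3**
Reactants: 6 2-chloro-1-(4-methoxyphenyl)ethanone
Product: 7 (R)-2-chloro-1-(4-methoxyphenyl)ethanol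
Conditions: Cp*RhCl[(S,S)-TsDPEN] (0.5 mol%), HCO2H/Et3N (5:2), EtOAc, 25 °C
Reagents that add atoms: none
Why: Noyori–Ikariya asymmetric transfer hydrogenation of an aryl ketone, in which the (S,S)-ligand should deliver hydride to the same face as in the reduction of acetophenone to (S)-1-phenylethanol, a face that here carries the descriptor R because CH2Cl outranks the aryl group, so that the C2 stereocentre of the target is set by the catalyst.

**Step 4**
Reactants: 7 (R)-2-chloro-1-(4-methoxyphenyl)ethanol; 5 6-tert-butoxy-2-fluoro-4-methoxy-3-(3-methylbut-2-en-1-yl)benzonitrile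
Product: 13 (S)-5-tert-butoxy-7-methoxy-2-(4-methoxyphenyl)-8-(3-methylbut-2-en-1-yl)chroman-4-one, via lithium alkoxide 8 (not isolated), via dilithio species 9 (not isolated), via open N-lithio ketimine 10 (not isolated), via open NH ketimine 11 (not isolated), via cyclic ketimine 12 (not isolated)
Conditions: n-BuLi (1.0 equiv), THF, −78 °C; LiC10H8 (lithium naphthalenide, 2.0 equiv), −78 °C; 5, −78 °C; AcOH (1.0 equiv), DMPU, −78 to 45 °C; 1 M aq. HCl, THF, 0 to 25 °C
Reagents that add atoms: water, O
Why: Proposed new method: a [3+3] annulation of a 1,3-dianion with a 2-fluorobenzonitrile as 1,3-bis-electrophile, reasoned as follows: the C–Li bond of 9 (a β-oxido alkyllithium of the kind known from reductive lithiation of chlorohydrin alkoxides, kept at −78 °C so that it does not lose Li2O) should add to the nitrile carbon of 5 as alkyllithiums do with 2-fluorobenzonitriles, which makes C3–C4 and ties the alkoxide next to the C–F bond. One equivalent of AcOH should then turn the N-lithio ketimine 10 into the neutral NH ketimine 11, whose C=N group activates the ortho carbon C8a, so that the lithium alkoxide can displace fluoride by addition–elimination (SNAr, the closest known type being alkoxide displacement of fluoride ortho to an imine, oxazoline or ketone), which makes O1–C8a. Ring C closes as a six-membered ring by attack of O1 on C8a (6-exo-trig, the charge passing to C4a and the C4=N group), and LiF leaves. No new stereocentre is formed: C2 comes from 7 and neither its C–O bond nor its C–H bond is involved, so the configuration should be carried over. Holding C4 at the ketimine level until the acidic work-up is the point of the design, because the open intermediate is then no aldolate that could fall back to aldehyde and enolate, and the closed one has no enolate that could open ring C to a chalcone, which is how flavanones lose C2 in base. The step needs chemoselectivity (C–Li before O–Li, nitrile before C–F), secured by the much higher reactivity of the alkyllithium at −78 °C, and site selectivity on ring A, secured because only C8a carries a leaving group while C5 carries tert-butoxy.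

**Step 5**
Reactants: 13 (S)-5-tert-butoxy-7-methoxy-2-(4-methoxyphenyl)-8-(3-methylbut-2-en-1-yl)chroman-4-one
Product: 14 flowerine [(S)-5-hydroxy-7-methoxy-2-(4-methoxyphenyl)-8-(3-methylbut-2-en-1-yl)chroman-4-one]
Conditions: TFA/CH2Cl2 (1:9), 0 °C
Reagents that add atoms: none
Why: Acidolysis of an aryl tert-butyl ether (loss of the tert-butyl cation as isobutene), eased by relief of the peri strain between O5 and C4=O and by the hydrogen bond of the freed phenol to the carbonyl, under conditions that contain no base, so that the prenyl alkene and the C2 centre should stay as they are.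

**Compound list**

1 | 2,6-difluoro-4-methoxybenzonitrile | N#Cc1c(F)cc(OC)cc1F | starting material
2 | (3-cyano-2,4-difluoro-6-methoxyphenyl)lithium | N#Cc1c(F)c([Li])c(OC)cc1F | intermediate
3 | (3-cyano-2,4-difluoro-6-methoxyphenyl)copper | N#Cc1c(F)c([Cu])c(OC)cc1F | intermediate
4 | 2,6-difluoro-4-methoxy-3-(3-methylbut-2-en-1-yl)benzonitrile | N#Cc1c(F)c(CC=C(C)C)c(OC)cc1F | intermediate
5 | 6-tert-butoxy-2-fluoro-4-methoxy-3-(3-methylbut-2-en-1-yl)benzonitrile | N#Cc1c(F)c(CC=C(C)C)c(OC)cc1OC(C)(C)C | intermediate
6 | 2-chloro-1-(4-methoxyphenyl)ethanone | COc1ccc(C(=O)CCl)cc1 | starting material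
7 | (R)-2-chloro-1-(4-methoxyphenyl)ethanol | COc1ccc([C@@H](O)CCl)cc1 | intermediate
8 | lithium (R)-2-chloro-1-(4-methoxyphenyl)ethan-1-olate | COc1ccc([C@@H](O[Li])CCl)cc1 | intermediate
9 | lithium (S)-2-lithio-1-(4-methoxyphenyl)ethan-1-olate | COc1ccc([C@@H](O[Li])C[Li])cc1 | intermediate
10 | lithium (S)-3-[6-tert-butoxy-2-fluoro-4-methoxy-3-(3-methylbut-2-en-1-yl)phenyl]-3-(lithioimino)-1-(4-methoxyphenyl)propan-1-olate | COc1ccc([C@@H](O[Li])CC(=N[Li])c2c(F)c(CC=C(C)C)c(OC)cc2OC(C)(C)C)cc1 | intermediate
11 | lithium (S)-3-[6-tert-butoxy-2-fluoro-4-methoxy-3-(3-methylbut-2-en-1-yl)phenyl]-3-imino-1-(4-methoxyphenyl)propan-1-olate | COc1ccc([C@@H](O[Li])CC(=N)c2c(F)c(CC=C(C)C)c(OC)cc2OC(C)(C)C)cc1 | intermediate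
12 | (S)-5-tert-butoxy-7-methoxy-2-(4-methoxyphenyl)-8-(3-methylbut-2-en-1-yl)chroman-4-imine | COc1ccc([C@@H]2CC(=N)c3c(OC(C)(C)C)cc(OC)c(CC=C(C)C)c3O2)cc1 | intermediate
13 | (S)-5-tert-butoxy-7-methoxy-2-(4-methoxyphenyl)-8-(3-methylbut-2-en-1-yl)chroman-4-one | COc1ccc([C@@H]2CC(=O)c3c(OC(C)(C)C)cc(OC)c(CC=C(C)C)c3O2)cc1 | intermediate
14 | flowerine, (S)-5-hydroxy-7-methoxy-2-(4-methoxyphenyl)-8-(3-methylbut-2-en-1-yl)chroman-4-one | COc1ccc([C@@H]2CC(=O)c3c(O)cc(OC)c(CC=C(C)C)c3O2)cc1 | target

**Count**

Total steps: 5. Longest linear sequence: 4 (steps 1, 2, 4, 5).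

**Steps most likely to fail**

Step 4. What may go wrong: loss of Li2O from the dilithio species (β-elimination to the styrene) before it has added to the hindered nitrile, or a ring closure so slow at the ketimine level that proton shifts in the open ketimine and intermolecular reactions take over. The fallback uses known reaction types only, sets out from 5 and comes back at 13, with C2 then set by a catalyst instead of being carried in. MeLi should add to the nitrile of 5 to give N-lithio-1-[6-tert-butoxy-2-fluoro-4-methoxy-3-(3-methylbut-2-en-1-yl)phenyl]ethan-1-imine F1, and cold aqueous HCl should give the methyl ketone 1-[6-tert-butoxy-2-fluoro-4-methoxy-3-(3-methylbut-2-en-1-yl)phenyl]ethan-1-one F2. Claisen condensation with ethyl formate (NaH, THF) should give sodium (Z)-3-[6-tert-butoxy-2-fluoro-4-methoxy-3-(3-methylbut-2-en-1-yl)phenyl]-3-oxoprop-1-en-1-olate F3, which on warming in DMF should close by SNAr of the enolate oxygen at the C–F carbon to 5-tert-butoxy-7-methoxy-8-(3-methylbut-2-en-1-yl)-4H-chromen-4-one F4. Enantioselective conjugate addition of 4-methoxyphenylboronic acid to F4 (Pd(OCOCF3)2, the enantiomer of the pyridine–oxazoline ligand t-BuPyOx that leads to 2S, NH4PF6, water, 1,2-dichloroethane, 60 °C) should then give 13.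

Step 2. What may go wrong: substitution of the fluorine beside the prenyl group because the steric discrimination is not sufficient, or base-induced migration of the prenyl double bond into conjugation with the ring. The fallback inverts the order of the two ring A steps, sets out from 1 and comes back at 5. tert-Butoxide is put first onto the symmetric nitrile 1 (KOt-Bu, THF, 0 °C), where no choice of site exists, to give 2-tert-butoxy-6-fluoro-4-methoxybenzonitrile F5. LiTMP at −78 °C should then remove the proton between F and OMe, which is more acidic than the one between the two alkoxy groups and is not shielded by the tert-butyl group, to give (4-tert-butoxy-3-cyano-2-fluoro-6-methoxyphenyl)lithium F6. CuBr·SMe2 should turn this into (4-tert-butoxy-3-cyano-2-fluoro-6-methoxyphenyl)copper F7, and prenyl bromide should give 5.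

Step 1. What may go wrong: bond formation at the substituted end of the allylic bromide (SN2′ mode), which would put a 1,1-dimethylallyl group on the ring. The fallback builds the prenyl group in two stages, sets out from 1 and comes back at 4. Arylcopper 3, made as in step 1, is allylated with allyl bromide, whose two ends are alike, to give 3-allyl-2,6-difluoro-4-methoxybenzonitrile F8. Cross-metathesis with 2-methylbut-2-ene (second-generation Grubbs catalyst RuCl2(=CHPh)(H2IMes)(PCy3), CH2Cl2, 40 °C) should give 4.

**Further compounds**

F1 | step 4 | N-lithio-1-[6-tert-butoxy-2-fluoro-4-methoxy-3-(3-methylbut-2-en-1-yl)phenyl]ethan-1-imine | CC(=N[Li])c1c(F)c(CC=C(C)C)c(OC)cc1OC(C)(C)C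
F2 | step 4 | 1-[6-tert-butoxy-2-fluoro-4-methoxy-3-(3-methylbut-2-en-1-yl)phenyl]ethan-1-one | CC(=O)c1c(F)c(CC=C(C)C)c(OC)cc1OC(C)(C)C
F3 | step 4 | sodium (Z)-3-[6-tert-butoxy-2-fluoro-4-methoxy-3-(3-methylbut-2-en-1-yl)phenyl]-3-oxoprop-1-en-1-olate | [Na+].[O-]/C=C\C(=O)c1c(F)c(CC=C(C)C)c(OC)cc1OC(C)(C)C
F4 | step 4 | 5-tert-butoxy-7-methoxy-8-(3-methylbut-2-en-1-yl)-4H-chromen-4-one | O=c1ccoc2c(CC=C(C)C)c(OC)cc(OC(C)(C)C)c12
F5 | step 2 | 2-tert-butoxy-6-fluoro-4-methoxybenzonitrile | N#Cc1c(F)cc(OC)cc1OC(C)(C)C
F6 | step 2 | (4-tert-butoxy-3-cyano-2-fluoro-6-methoxyphenyl)lithium | N#Cc1c(F)c([Li])c(OC)cc1OC(C)(C)C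
F7 | step 2 | (4-tert-butoxy-3-cyano-2-fluoro-6-methoxyphenyl)copper | N#Cc1c(F)c([Cu])c(OC)cc1OC(C)(C)C
F8 | step 1 | 3-allyl-2,6-difluoro-4-methoxybenzonitrile | N#Cc1c(F)c(CC=C)c(OC)cc1F
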